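**Strategy**

The route rests on recognising the five-membered ring C1–C7–C6–C5–C8 of the bicyclo[3.2.1]octane as a cyclopentanone (C8=O) whose two α-carbons, C1 and C5, are bridged by a malonyl unit, the enolised β-diketone C2–C3–C4. An Effenberger-type α,α′-annulation of malonyl dichloride onto a silyl enol ether forges both acyl–bridgehead bonds (C1–C2 and C4–C5), both quaternary centres and the six- and seven-membered rings in one operation. Its precursor is a monocyclic, bis-silylated 2-methyl-5-prenylcyclopentanone enol ether whose only fixed stereocentre (future C6) steers the bridge to the opposite face; the acyl side chain is added last.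

Key step: step 5

Assumption: (R)-2-methylbutanoic acid, isopropenylmagnesium bromide solution and malonyl dichloride are taken as commercial; compounds 10, 11, 13, 14 and the F compounds derived from them are drawn as one of their rapidly interconverting enol tautomers.

Numbering used in the text: bicyclic compounds carry bicyclo[3.2.1]octane locants (C1 prenyl bridgehead, C2–C4 β-diketone bridge, C5 methyl bridgehead, C6 carbinol-bearing CH, C7 CH2, C8 bridging ketone). Monocyclic compounds carry cyclopentanone locants (C1 carbonyl, C2 methyl, C3 side chain, C5 prenyl), which become C8, C5, C6 and C1 of the bicycle.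

**Route**

Step 1
Reactants: 1 2-methylcyclopent-2-en-1-one; 2 isopropenylmagnesium bromide
Product: 3 (2S,3R)-2-methyl-3-(prop-1-en-2-yl)cyclopentan-1-one
Conditions: CuBr·SMe2 (5 mol %), Rev-JosiPhos-type ferrocenyl diphosphine (6 mol %, enantiomer giving 3R), tBuOMe, −78 °C; then sat. aq NH4Cl
Reagents that add atoms: none
Why: Copper-catalysed asymmetric conjugate addition of a Grignard reagent to 2-methylcyclopent-2-enone, a substrate class on which this catalyst type is established; the chiral diphosphine–CuBr complex selects the enone face and sets C3 (R), while C2 arises on protonation of the magnesium enolate, is expected mainly trans, and is of no consequence because it is made planar again in step 5.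

Step 2
Reactants: 3 (2S,3R)-2-methyl-3-(prop-1-en-2-yl)cyclopentan-1-one
Product: 4 (2S,3R)-3-(2-hydroxypropan-2-yl)-2-methylcyclopentan-1-one
Conditions: Co(acac)2 (20 mol %), PhSiH3 (2.5 equiv), O2 (1 atm), THF, rt
Reagents that add atoms: dioxygen, O=O
Why: Mukaiyama hydration (hydrogen-atom transfer from a cobalt hydride to the 1,1-disubstituted alkene, trapping of the tertiary radical by O2, reduction of the peroxide by the silane) should give the Markovnikov tertiary alcohol while the saturated ketone stays inert; no stereocentre is formed or touched.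

Step 3
Reactants: 4 (2S,3R)-3-(2-hydroxypropan-2-yl)-2-methylcyclopentan-1-one; 5 1-bromo-3-methylbut-2-ene (prenyl bromide)
Product: 6 (2S,3R,5R)-3-(2-hydroxypropan-2-yl)-2-methyl-5-(3-methylbut-2-en-1-yl)cyclopentan-1-one
Conditions: LDA (2.2 equiv), THF, −78 °C; then 5 (1.1 equiv), −78 to −30 °C; H2O
Reagents that add atoms: none
Why: Kinetic enolate alkylation of the alkoxide–enolate dianion: LDA should remove a proton from the unhindered C5 methylene in preference to the C2 methine next to the carbinol-bearing carbon, and SN2 alkylation is expected anti to the C3 substituent (new C5 centre, drawn R, of no consequence because C5 becomes sp2 in step 4).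

Step 4
Reactants: 6 (2S,3R,5R)-3-(2-hydroxypropan-2-yl)-2-methyl-5-(3-methylbut-2-en-1-yl)cyclopentan-1-one
Product: 7 trimethyl{[(4R,5S)-5-methyl-2-(3-methylbut-2-en-1-yl)-4-{2-[(trimethylsilyl)oxy]propan-2-yl}cyclopent-1-en-1-yl]oxy}silane
Conditions: TMSOTf (2.4 equiv), Et3N (4 equiv), CH2Cl2, 0 °C; pentane/aq NaHCO3 work-up, used crude
Reagents that add atoms: trimethylsilyl trifluoromethanesulfonate (TMSOTf), C[Si](C)(C)OS(=O)(=O)C(F)(F)F
Why: Soft enolisation/silylation converts the ketone into its trimethylsilyl enol ether and masks the tertiary alcohol as its trimethylsilyl ether in the same operation; the C1=C5 isomer is expected to predominate because the C1=C2 isomer suffers allylic strain with the C3 substituent, any C1=C2 isomer converges to the same product in step 5, and no stereocentre is formed.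

Step 5
Reactants: 7 trimethyl{[(4R,5S)-5-methyl-2-(3-methylbut-2-en-1-yl)-4-{2-[(trimethylsilyl)oxy]propan-2-yl}cyclopent-1-en-1-yl]oxy}silane; 8 malonyl dichloride
Product: 11 (1S,5R,6R)-4-hydroxy-6-(2-hydroxypropan-2-yl)-5-methyl-1-(3-methylbut-2-en-1-yl)bicyclo[3.2.1]oct-3-ene-2,8-dione, via keto acid chloride 9 (not isolated), via silyl ether 10 (not isolated)
Conditions: 8 (1.5 equiv), Et2O, −20 °C to rt, 24 h; then 1 M HCl, THF, 0 °C
Reagents that add atoms: none
Why: Effenberger cyclization: the prenyl-bearing enol ether carbon (future C1) C-acylates malonyl dichloride with loss of Me3SiCl to give keto acid chloride 9 (bond C1–C2), the ketone then enolises toward the methyl-bearing α-carbon (future C5) and this enol carbon attacks the second acid chloride with loss of HCl (bond C4–C5). The closest known reaction type is the α,α′-annulation of 2,6-disubstituted cyclohexanone enol ethers with malonyl dichloride to bicyclo[3.3.1]nonane-2,4,9-triones, here run on a cyclopentanone enol ether. The second bond closes the six-membered ring C1–C2–C3–C4–C5–C8 in a 6-(enolendo)-exo-trig mode and, with the same bond, the seven-membered ring C1 to C7 of the bicycle. The two new quaternary bridgeheads are controlled by the one stereocentre of 7 (future C6): the first acylation should occur on the ring face opposite the bulky Me2C(OSiMe3) group, the bridge can only close on that same face, and at C5 this is again the face anti to the neighbouring group, so methyl and prenyl end up syn to the C6 substituent. The step needs C- over O-acylation and attack on one face; full substitution of both α-carbons blocks the usual diversion to 4-hydroxypyran-2-ones, and material acylated on the wrong face cannot bridge and is lost on work-up instead of giving a diastereomer. Aqueous acid in the work-up cleaves the tertiary silyl ether of 10 to give 11.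

Step 6
Reactants: 11 (1S,5R,6R)-4-hydroxy-6-(2-hydroxypropan-2-yl)-5-methyl-1-(3-methylbut-2-en-1-yl)bicyclo[3.2.1]oct-3-ene-2,8-dione; 12 (2R)-2-methylbutanoic acid
Product: 14 (1R,5R,6R)-4-hydroxy-6-(2-hydroxypropan-2-yl)-5-methyl-3-[(2R)-2-methylbutanoyl]-1-(3-methylbut-2-en-1-yl)bicyclo[3.2.1]oct-3-ene-2,8-dione, via enol ester 13 (not isolated)
Conditions: DCC (1.2 equiv), DMAP (1.2 equiv), CH2Cl2, 0 °C to rt
Reagents that add atoms: none
Why: Steglich-type O-acylation of the acidic enol by the DCC-activated acid should give enol ester 13, which DMAP converts in the same flask into the C-acyl triketone by O-to-C acyl migration through an acylpyridinium/enolate ion pair, the known route to 2-acyl-1,3-diones; the hindered tertiary alcohol is not acylated and the (R) centre of the acid is carried over unchanged.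

**Compound list**

1 | 2-methylcyclopent-2-en-1-one | CC1=CCCC1=O | starting material
2 | isopropenylmagnesium bromide (prop-1-en-2-ylmagnesium bromide) | CC(=C)[Mg]Br | starting material
3 | (2S,3R)-2-methyl-3-(prop-1-en-2-yl)cyclopentan-1-one | C[C@@H]1C(=O)CC[C@H]1C(C)=C | intermediate
4 | (2S,3R)-3-(2-hydroxypropan-2-yl)-2-methylcyclopentan-1-one | C[C@@H]1C(=O)CC[C@H]1C(C)(C)O | intermediate
5 | 1-bromo-3-methylbut-2-ene (prenyl bromide) | CC(C)=CCBr | starting material
6 | (2S,3R,5R)-3-(2-hydroxypropan-2-yl)-2-methyl-5-(3-methylbut-2-en-1-yl)cyclopentan-1-one (C5 epimer equally usable) | C[C@@H]1C(=O)[C@H](CC=C(C)C)C[C@H]1C(C)(C)O | intermediate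
7 | trimethyl{[(4R,5S)-5-methyl-2-(3-methylbut-2-en-1-yl)-4-{2-[(trimethylsilyl)oxy]propan-2-yl}cyclopent-1-en-1-yl]oxy}silane | C[C@@H]1C(O[Si](C)(C)C)=C(CC=C(C)C)C[C@H]1C(C)(C)O[Si](C)(C)C | intermediate
8 | malonyl dichloride (propanedioyl dichloride) | O=C(Cl)CC(=O)Cl | starting material
9 | 3-[(1S,3S,4R)-3-methyl-1-(3-methylbut-2-en-1-yl)-2-oxo-4-{2-[(trimethylsilyl)oxy]propan-2-yl}cyclopentyl]-3-oxopropanoyl chloride; not isolated | C[C@@H]1C(=O)[C@](CC=C(C)C)(C(=O)CC(=O)Cl)C[C@H]1C(C)(C)O[Si](C)(C)C | intermediate
10 | (1S,5R,6R)-4-hydroxy-5-methyl-1-(3-methylbut-2-en-1-yl)-6-{2-[(trimethylsilyl)oxy]propan-2-yl}bicyclo[3.2.1]oct-3-ene-2,8-dione; not isolated | C1=C(O)[C@]2(C)C(=O)[C@@](CC=C(C)C)(C[C@H]2C(C)(C)O[Si](C)(C)C)C1=O | intermediate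
11 | (1S,5R,6R)-4-hydroxy-6-(2-hydroxypropan-2-yl)-5-methyl-1-(3-methylbut-2-en-1-yl)bicyclo[3.2.1]oct-3-ene-2,8-dione | C1=C(O)[C@]2(C)C(=O)[C@@](CC=C(C)C)(C[C@H]2C(C)(C)O)C1=O | intermediate
12 | (2R)-2-methylbutanoic acid | CC[C@@H](C)C(=O)O | starting material
13 | (1S,5R,6R)-6-(2-hydroxypropan-2-yl)-5-methyl-1-(3-methylbut-2-en-1-yl)-2,8-dioxobicyclo[3.2.1]oct-3-en-4-yl (2R)-2-methylbutanoate; not isolated | C1=C(OC(=O)[C@H](C)CC)[C@]2(C)C(=O)[C@@](CC=C(C)C)(C[C@H]2C(C)(C)O)C1=O | intermediate
14 | (1R,5R,6R)-4-hydroxy-6-(2-hydroxypropan-2-yl)-5-methyl-3-[(2R)-2-methylbutanoyl]-1-(3-methylbut-2-en-1-yl)bicyclo[3.2.1]oct-3-ene-2,8-dione | CC[C@@H](C)C(=O)C1=C(O)[C@]2(C)C(=O)[C@@](CC=C(C)C)(C[C@H]2C(C)(C)O)C1=O | target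

**Count**

Total steps: 6. Longest linear sequence: 6 steps (1 to 14).

**Steps most likely to fail**

Step 5 (key step). The annulation may stall after the first acylation because the ring closure goes through oxygen instead of carbon, or because the first acylation takes the wrong face. HCl formed in the closure may also strip the tertiary silyl ether early or add to the prenyl alkene. The fallback installs the prenyl group after the annulation, so that only one quaternary centre is made in the ring-forming event. It sets out from 4 and comes back at 11.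
- TMSOTf/Et3N on 4 should give bis-silyl enol ether F3.
- Malonyl dichloride and the acidic work-up of step 5 should then give des-prenyl trione F4; here the first acylation takes place at the methyl-bearing carbon, directly anti to the adjacent substituent.
- O-Methylation (Me3SiCHN2, MeOH/toluene) and separation from the regioisomer gives methyl enol ether F5, which has the carbonyl next to the bridgehead C–H.
- Bridgehead lithiation with LDA (2.2 equiv, THF, −78 °C), a reaction known for the homologous bicyclo[3.3.1]nonane trione enol ethers, and trapping with 5 should give prenylated methyl enol ether F6 with the configuration enforced by the bicycle.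
- LiOH in aqueous dioxane with warming cleaves the vinylogous ester and returns 11.

Step 1. An sp2 Grignard reagent on an α-substituted enone may give competing 1,2-addition and poor facial selectivity under catalyst control. The fallback replaces catalyst control by a stoichiometric sulfinyl auxiliary. It sets out from 2 and comes back at 3.
- Grignard reagent 2 is added at −78 °C in THF to (S)-2-(4-methylphenylsulfinyl)cyclopent-2-en-1-one pre-complexed with ZnBr2. This chelation-controlled conjugate addition, with entry anti to the tolyl group, should give β-keto sulfoxide F1.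
- C-Methylation (K2CO3, MeI, acetone) gives methylated sulfoxide F2.
- Aluminium amalgam in aqueous THF cleaves the C–S bond and, after equilibration of C2, returns 3.

Step 6. The activated acid may enolise (acylpyridinium or ketene), which would erode the configuration of the acyl α-stereocentre, and the O-to-C acyl migration may be incomplete at the hindered dione. The fallback acylates a C3 carbanion at low temperature instead. It sets out from 11 (with acid 12) and comes back at 14.
- O-Methylation of 11 (Me3SiCHN2) gives methyl enol ether F6, the compound also met in the fallback for step 5; both regioisomers are usable here.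
- Acid 12 is converted with oxalyl chloride and catalytic DMF into acid chloride F7.
- LiTMP (2.2 equiv, THF, −78 °C) forms the alkoxide and lithiates the vinylic C3–H; the vinyllithium is acylated by F7 at −78 °C to give acylated methyl enol ether F8 under conditions where the α-stereocentre should not enolise.
- LiOH in aqueous dioxane removes the methyl group and gives 14.

**Further compounds**

F1 | step 1 | (3S)-2-(4-methylphenylsulfinyl)-3-(prop-1-en-2-yl)cyclopentan-1-one (2,3-trans; sulfur geometry unchanged from the auxiliary) | Cc1ccc(cc1)[S@](=O)[C@@H]1C(=O)CC[C@H]1C(C)=C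
F2 | step 1 | (3S)-2-methyl-2-(4-methylphenylsulfinyl)-3-(prop-1-en-2-yl)cyclopentan-1-one (methyl trans to isopropenyl; sulfur geometry unchanged) | Cc1ccc(cc1)[S@](=O)[C@@]1(C)C(=O)CC[C@H]1C(C)=C
F3 | step 5 | trimethyl{[(3R)-2-methyl-3-{2-[(trimethylsilyl)oxy]propan-2-yl}cyclopent-1-en-1-yl]oxy}silane | CC1=C(O[Si](C)(C)C)CC[C@H]1C(C)(C)O[Si](C)(C)C
F4 | step 5 | (1S,5R,6R)-4-hydroxy-6-(2-hydroxypropan-2-yl)-5-methylbicyclo[3.2.1]oct-3-ene-2,8-dione | C1=C(O)[C@]2(C)C(=O)[C@@H](C[C@H]2C(C)(C)O)C1=O
F5 | step 5 | (1S,5R,6R)-6-(2-hydroxypropan-2-yl)-4-methoxy-5-methylbicyclo[3.2.1]oct-3-ene-2,8-dione | C1=C(OC)[C@]2(C)C(=O)[C@@H](C[C@H]2C(C)(C)O)C1=O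
F6 | step 5 | (1S,5R,6R)-6-(2-hydroxypropan-2-yl)-4-methoxy-5-methyl-1-(3-methylbut-2-en-1-yl)bicyclo[3.2.1]oct-3-ene-2,8-dione | C1=C(OC)[C@]2(C)C(=O)[C@@](CC=C(C)C)(C[C@H]2C(C)(C)O)C1=O
F7 | step 6 | (2R)-2-methylbutanoyl chloride | CC[C@@H](C)C(=O)Cl
F8 | step 6 | (1R,5R,6R)-6-(2-hydroxypropan-2-yl)-4-methoxy-5-methyl-3-[(2R)-2-methylbutanoyl]-1-(3-methylbut-2-en-1-yl)bicyclo[3.2.1]oct-3-ene-2,8-dione | CC[C@@H](C)C(=O)C1=C(OC)[C@]2(C)C(=O)[C@@](CC=C(C)C)(C[C@H]2C(C)(C)O)C1=O
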